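**Plan**
- Retrosynthesis: cut O1–C2 (pyran ether closure), then C2–C3 (one-carbon homologation of a C3 boronic ester), then C3–C1' and C4–C4a together (three-component coupling across a vinyl boronate), and in ring A the C6–prenyl bond.
- Enabling feature: C3–C4 is a two-carbon bridge from C1' of ring B to C4a of ring A, so one vinyl boronate takes ring B on its boron-bearing carbon and ring A on its terminus while boron marks the place of C2. In ring A the O5 methyl ether lies between C4a and C6, so a symmetric dibromide serves both positions.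
- Forward: 5-methoxyresorcinol → bis-silyl ether → dibromide → prenylated ring A bromide; 4-bromo-3-methoxyphenol → silyl ether → aryllithium; conjunctive coupling; homologation and oxidation; desilylation; closure of the pyran ring, the only ring formed, last.
- Stereochemistry: C3 is set in the coupling by the chiral diphosphine on palladium, carried with retention through the homologation, and is not a reacting centre afterwards.

Key step: step 5

Remark: isoflavan numbering is used (O1, C2, C3, C4, C4a, C5–C8, C8a; ring B C1'–C6'); TIPS = triisopropylsilyl.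
Assumption: the (Sp,Sp) ligand is taken, by analogy with simple aryl partners, to give the (R)-boronic ester; if the sense proves opposite, the mirror-image ligand is used and nothing else changes.

**Step 1**
Reactants: 1 5-methoxyresorcinol
Product: 2 1-methoxy-3,5-bis(triisopropylsilyloxy)benzene
Conditions: TIPSCl (2.3 equiv), imidazole, DMF, rt
Reagents that add atoms: triisopropylsilyl chloride, CC(C)[Si](Cl)(C(C)C)C(C)C
Why: Imidazole-promoted silyl ether formation on both phenols gives bulky, base-stable ethers that later shield C8, the carbon between them.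

**Step 2**
Reactants: 2 1-methoxy-3,5-bis(triisopropylsilyloxy)benzene
Product: 3 2,4-dibromo-3-methoxy-1,5-bis(triisopropylsilyloxy)benzene
Conditions: NBS (2.05 equiv), MeCN, 0 °C → rt, dark
Reagents that add atoms: N-bromosuccinimide, O=C1CCC(=O)N1Br
Why: Electrophilic aromatic bromination should take the two open positions beside the methoxy group, each para to a silyloxy group, because the carbon between the two triisopropylsilyloxy groups is shielded; the brominating agent is used before any alkene is present.

**Step 3**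
Reactants: 3 2,4-dibromo-3-methoxy-1,5-bis(triisopropylsilyloxy)benzene; 4 prenyl bromide
Product: 6 1-bromo-2-methoxy-3-(3-methylbut-2-enyl)-4,6-bis(triisopropylsilyloxy)benzene, via aryllithium 5 (not isolated)
Conditions: n-BuLi (1.05 equiv), THF, −78 °C; CuBr·SMe2 (10 mol %), 4, −78 → 0 °C
Reagents that add atoms: none
Why: Bromine–lithium exchange on one of two equivalent bromides (the aryllithium resists a second exchange) followed by copper-catalysed allylic substitution at the primary terminus of prenyl bromide fixes the prenyl group at C6 and leaves bromine at C4a by symmetry.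

**Step 4**
Reactants: 7 4-bromo-3-methoxyphenol
Product: 8 (4-bromo-3-methoxyphenoxy)triisopropylsilane
Conditions: TIPSCl (1.2 equiv), imidazole, DMF, rt
Reagents that add atoms: triisopropylsilyl chloride, CC(C)[Si](Cl)(C(C)C)C(C)C
Why: Silyl ether formation masks O4' against the organolithium and matches the ring A groups, so one fluoride treatment later frees all phenols.

**Step 5**
Reactants: 8 (4-bromo-3-methoxyphenoxy)triisopropylsilane; 9 vinylboronic acid pinacol ester; 6 1-bromo-2-methoxy-3-(3-methylbut-2-enyl)-4,6-bis(triisopropylsilyloxy)benzene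
Product: 12 (R)-2-{1-(2-methoxy-4-triisopropylsilyloxyphenyl)-2-[2-methoxy-3-(3-methylbut-2-enyl)-4,6-bis(triisopropylsilyloxy)phenyl]ethyl}-4,4,5,5-tetramethyl-1,3,2-dioxaborolane, via ring B aryllithium 10 (not isolated), via vinyl borate 11 (not isolated)
Conditions: t-BuLi (2 equiv), Et2O, −78 °C; 9, −78 °C → rt; solvent swap to THF; 6, Pd(OAc)2 (5 mol %), (Sp,Sp)-1,1'-bis[bis(4-methoxy-3,5-dimethylphenyl)phosphino]-2,2'-bis[(R)-α-(dimethylamino)benzyl]ferrocene (6 mol %), KO3SCF3 (2.5 equiv), THF, 60 °C
Reagents that add atoms: none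
Why: Zerovalent palladium inserts into the C4a–Br bond of 6, and exchange of bromide for triflate (bromide leaving as KBr) gives a cationic divalent palladium aryl that binds the vinyl group of borate 11. The ring B aryl group then shifts from boron to the adjacent carbon anti to palladium (1,2-metallate shift, forming C3–C1'), and reductive elimination from the alkyl(aryl)palladium forms C4–C4a and returns zerovalent palladium. The closest known reaction type is the palladium-catalysed enantioselective conjunctive cross-coupling of vinylboron ate complexes with aryl halides in the presence of a triflate salt. No ring is closed. The new stereocenter C3 is controlled by the chiral ferrocenyl diphosphine, which decides the alkene face that palladium occupies during the anti migration, and the secondary benzylic boronic ester formed is configurationally stable. The step needs the conjunctive pathway to outrun direct Suzuki-type transfer of aryl or vinyl from boron, which the chelating diphosphine, the cationic palladium centre and the electron-rich, readily migrating ortho-methoxyaryl group should secure, while the silyl group on O8a can turn toward C8–H and leave the C4a–Pd site accessible.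

**Step 6**
Reactants: 12 (R)-1,2-diarylethyl boronic ester
Product: 15 (R)-2-(2-methoxy-4-triisopropylsilyloxyphenyl)-3-[2-methoxy-3-(3-methylbut-2-enyl)-4,6-bis(triisopropylsilyloxy)phenyl]propan-1-ol, via chloromethyl borate 13 (not isolated), via primary boronic ester 14 (not isolated)
Conditions: BrCH2Cl (3 equiv), n-BuLi (2.5 equiv), THF, −78 °C → rt; then NaBO3·4H2O, THF/H2O, rt
Reagents that add atoms: bromochloromethane, ClCBr; sodium perborate tetrahydrate, [Na+].[O-]OB=O.O.O.O.O
Why: In a Matteson homologation chloromethyllithium adds to boron and C3 migrates with retention while chloride leaves, which inserts C2, and the primary boronic ester is then oxidised in the same flask by perborate without touching the silyl ethers or the alkene.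

**Step 7**
Reactants: 15 (R)-tris-silylated primary alcohol
Product: 16 (R)-4-[3-hydroxy-2-(4-hydroxy-2-methoxyphenyl)propyl]-5-methoxy-6-(3-methylbut-2-enyl)benzene-1,3-diol
Conditions: TBAF (3.5 equiv), THF, 0 °C; aq NH4Cl
Reagents that add atoms: none
Why: Fluoride-mediated cleavage of the three aryl silyl ethers, driven by the Si–F bond, frees all phenols under conditions that affect neither the prenyl alkene nor C3.

**Step 8**
Reactants: 16 (R)-triphenol primary alcohol
Product: 17 (3R)-3-(4-hydroxy-2-methoxyphenyl)-5-methoxy-6-(3-methylbut-2-enyl)chroman-7-ol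
Conditions: PPh3 (1.5 equiv), DIAD (1.5 equiv), THF (0.01 M), 0 °C → rt
Reagents that add atoms: none
Why: In an intramolecular Mitsunobu etherification only the O8a phenol can reach the activated C2 (6-exo-tet closure of the pyran ring), the reacting carbon is a CH2 so C3 is untouched, and high dilution should suppress alkylation of the other two phenols.

**Compound list**
1 | 5-methoxyresorcinol | COc1cc(O)cc(O)c1 | starting material
2 | 1-methoxy-3,5-bis(triisopropylsilyloxy)benzene | COc1cc(O[Si](C(C)C)(C(C)C)C(C)C)cc(O[Si](C(C)C)(C(C)C)C(C)C)c1 | intermediate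
3 | 2,4-dibromo-3-methoxy-1,5-bis(triisopropylsilyloxy)benzene | COc1c(Br)c(O[Si](C(C)C)(C(C)C)C(C)C)cc(O[Si](C(C)C)(C(C)C)C(C)C)c1Br | intermediate
4 | prenyl bromide (1-bromo-3-methylbut-2-ene) | CC(C)=CCBr | starting material
5 | 3-bromo-2-methoxy-4,6-bis(triisopropylsilyloxy)phenyllithium (not isolated) | COc1c(Br)c(O[Si](C(C)C)(C(C)C)C(C)C)cc(O[Si](C(C)C)(C(C)C)C(C)C)c1[Li] | intermediate
6 | 1-bromo-2-methoxy-3-(3-methylbut-2-enyl)-4,6-bis(triisopropylsilyloxy)benzene (ring A bromide) | COc1c(Br)c(O[Si](C(C)C)(C(C)C)C(C)C)cc(O[Si](C(C)C)(C(C)C)C(C)C)c1CC=C(C)C | intermediate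
7 | 4-bromo-3-methoxyphenol | COc1cc(O)ccc1Br | starting material
8 | (4-bromo-3-methoxyphenoxy)triisopropylsilane | COc1cc(O[Si](C(C)C)(C(C)C)C(C)C)ccc1Br | intermediate
9 | vinylboronic acid pinacol ester | C=CB1OC(C)(C)C(C)(C)O1 | starting material
10 | 2-methoxy-4-(triisopropylsilyloxy)phenyllithium (ring B aryllithium, not isolated) | COc1cc(O[Si](C(C)C)(C(C)C)C(C)C)ccc1[Li] | intermediate
11 | lithium (2-methoxy-4-triisopropylsilyloxyphenyl)(vinyl)(pinacolato)borate (not isolated) | [Li+].C=C[B-]1(c2ccc(O[Si](C(C)C)(C(C)C)C(C)C)cc2OC)OC(C)(C)C(C)(C)O1 | intermediate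
12 | (R)-2-{1-(2-methoxy-4-triisopropylsilyloxyphenyl)-2-[2-methoxy-3-(3-methylbut-2-enyl)-4,6-bis(triisopropylsilyloxy)phenyl]ethyl}-4,4,5,5-tetramethyl-1,3,2-dioxaborolane | COc1cc(O[Si](C(C)C)(C(C)C)C(C)C)ccc1[C@@H](Cc1c(O[Si](C(C)C)(C(C)C)C(C)C)cc(O[Si](C(C)C)(C(C)C)C(C)C)c(CC=C(C)C)c1OC)B1OC(C)(C)C(C)(C)O1 | intermediate
13 | lithium (chloromethyl)borate of 12, (R) at C3 (not isolated) | [Li+].COc1cc(O[Si](C(C)C)(C(C)C)C(C)C)ccc1[C@@H](Cc1c(O[Si](C(C)C)(C(C)C)C(C)C)cc(O[Si](C(C)C)(C(C)C)C(C)C)c(CC=C(C)C)c1OC)[B-]1(CCl)OC(C)(C)C(C)(C)O1 | intermediate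
14 | (R)-2-{2-(2-methoxy-4-triisopropylsilyloxyphenyl)-3-[2-methoxy-3-(3-methylbut-2-enyl)-4,6-bis(triisopropylsilyloxy)phenyl]propyl}-4,4,5,5-tetramethyl-1,3,2-dioxaborolane (not isolated) | COc1cc(O[Si](C(C)C)(C(C)C)C(C)C)ccc1[C@@H](Cc1c(O[Si](C(C)C)(C(C)C)C(C)C)cc(O[Si](C(C)C)(C(C)C)C(C)C)c(CC=C(C)C)c1OC)CB1OC(C)(C)C(C)(C)O1 | intermediate
15 | (R)-2-(2-methoxy-4-triisopropylsilyloxyphenyl)-3-[2-methoxy-3-(3-methylbut-2-enyl)-4,6-bis(triisopropylsilyloxy)phenyl]propan-1-ol | COc1cc(O[Si](C(C)C)(C(C)C)C(C)C)ccc1[C@@H](Cc1c(O[Si](C(C)C)(C(C)C)C(C)C)cc(O[Si](C(C)C)(C(C)C)C(C)C)c(CC=C(C)C)c1OC)CO | intermediate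
16 | (R)-4-[3-hydroxy-2-(4-hydroxy-2-methoxyphenyl)propyl]-5-methoxy-6-(3-methylbut-2-enyl)benzene-1,3-diol | COc1cc(O)ccc1[C@@H](Cc1c(O)cc(O)c(CC=C(C)C)c1OC)CO | intermediate
17 | (3R)-3-(4-hydroxy-2-methoxyphenyl)-5-methoxy-6-(3-methylbut-2-enyl)chroman-7-ol | COc1cc(O)ccc1[C@@H]1COc2cc(O)c(CC=C(C)C)c(OC)c2C1 | target

**Count**
Total step count: 8. Longest linear sequence: 7 steps (steps 1, 2, 3, 5, 6, 7, 8); ring B joins after one step.

**Steps most likely to fail**

Step 5. Oxidative addition to the electron-rich, di-ortho-oxygenated bromide may be slow, direct Suzuki-type transfer from boron may compete, and facial selectivity may be poor with so hindered a palladium aryl. The fallback forms the same boronic ester by lithiation–borylation; it sets out from 6 and 8 and comes back at 12.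
- Bromide 6 is exchanged with n-BuLi (THF, −78 °C) to the ring A aryllithium F1, which opens ethylene oxide in the presence of BF3·OEt2 to give the 2-arylethanol F2.
- N,N-Diisopropylcarbamoyl chloride and Et3N convert F2 into the carbamate F3.
- Aryllithium 10, made from 8 as in step 5, is quenched with 2-isopropoxy-4,4,5,5-tetramethyl-1,3,2-dioxaborolane to give the ring B pinacol boronic ester F4.
- s-BuLi and (−)-sparteine in Et2O at −78 °C remove the pro-S proton next to oxygen of F3 to give the configurationally stable (S)-lithiated carbamate F5.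
- F5 adds to F4 with retention to give the borate F6; on warming, ring B migrates from boron to carbon with inversion as the carbamate leaves, which should give (R)-12.

Step 2. Bromination may also occur at the carbon between the two silyloxy groups, or run on to the tribromide. The fallback takes its selectivity from free hydroxyl groups instead of steric shielding; it sets out from 1 and comes back at 3. Diphenol 1 is treated with NBS (2 equiv, MeCN, 0 °C), each bromine entering para to a hydroxyl as in the 4,6-dibromination of resorcinol, to give 4,6-dibromo-5-methoxybenzene-1,3-diol F7. Silylation of F7 with TIPSCl and imidazole then gives 3.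

Step 8. Intermolecular etherification by the O7 or O4' phenol, or elimination across C2–C3, may erode the ring closure. The fallback closes the ring by phenoxide displacement instead of alcohol activation in the presence of free phenols; it sets out from 15 and comes back at 17. Alcohol 15 is converted with methanesulfonyl chloride and Et3N (CH2Cl2, 0 °C) into the mesylate F8. TBAF in dilute THF then removes the three silyl groups to give the triphenol mesylate F9 as its phenoxide, whose O8a oxygen displaces the primary mesylate (intramolecular SN2, six-membered ring) to give 17 directly.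

**Further compounds**
F1 | step 5 | 2-methoxy-3-(3-methylbut-2-enyl)-4,6-bis(triisopropylsilyloxy)phenyllithium | COc1c([Li])c(O[Si](C(C)C)(C(C)C)C(C)C)cc(O[Si](C(C)C)(C(C)C)C(C)C)c1CC=C(C)C
F2 | step 5 | 2-[2-methoxy-3-(3-methylbut-2-enyl)-4,6-bis(triisopropylsilyloxy)phenyl]ethanol | COc1c(CCO)c(O[Si](C(C)C)(C(C)C)C(C)C)cc(O[Si](C(C)C)(C(C)C)C(C)C)c1CC=C(C)C
F3 | step 5 | 2-[2-methoxy-3-(3-methylbut-2-enyl)-4,6-bis(triisopropylsilyloxy)phenyl]ethyl N,N-diisopropylcarbamate | COc1c(CCOC(=O)N(C(C)C)C(C)C)c(O[Si](C(C)C)(C(C)C)C(C)C)cc(O[Si](C(C)C)(C(C)C)C(C)C)c1CC=C(C)C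
F4 | step 5 | 2-(2-methoxy-4-triisopropylsilyloxyphenyl)-4,4,5,5-tetramethyl-1,3,2-dioxaborolane | COc1cc(O[Si](C(C)C)(C(C)C)C(C)C)ccc1B1OC(C)(C)C(C)(C)O1
F5 | step 5 | (S)-1-lithio-2-[2-methoxy-3-(3-methylbut-2-enyl)-4,6-bis(triisopropylsilyloxy)phenyl]ethyl N,N-diisopropylcarbamate | COc1c(C[C@H]([Li])OC(=O)N(C(C)C)C(C)C)c(O[Si](C(C)C)(C(C)C)C(C)C)cc(O[Si](C(C)C)(C(C)C)C(C)C)c1CC=C(C)C
F6 | step 5 | lithium borate from F5 and F4 (boron on the carbamate-bearing carbon, configuration retained) | [Li+].COc1c(C[C@H]([B-]2(c3ccc(O[Si](C(C)C)(C(C)C)C(C)C)cc3OC)OC(C)(C)C(C)(C)O2)OC(=O)N(C(C)C)C(C)C)c(O[Si](C(C)C)(C(C)C)C(C)C)cc(O[Si](C(C)C)(C(C)C)C(C)C)c1CC=C(C)C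
F7 | step 2 | 4,6-dibromo-5-methoxybenzene-1,3-diol | COc1c(Br)c(O)cc(O)c1Br
F8 | step 8 | (R)-2-(2-methoxy-4-triisopropylsilyloxyphenyl)-3-[2-methoxy-3-(3-methylbut-2-enyl)-4,6-bis(triisopropylsilyloxy)phenyl]propyl methanesulfonate | COc1cc(O[Si](C(C)C)(C(C)C)C(C)C)ccc1[C@@H](Cc1c(O[Si](C(C)C)(C(C)C)C(C)C)cc(O[Si](C(C)C)(C(C)C)C(C)C)c(CC=C(C)C)c1OC)COS(C)(=O)=O
F9 | step 8 | (R)-3-[2,4-dihydroxy-6-methoxy-5-(3-methylbut-2-enyl)phenyl]-2-(4-hydroxy-2-methoxyphenyl)propyl methanesulfonate | COc1cc(O)ccc1[C@@H](Cc1c(O)cc(O)c(CC=C(C)C)c1OC)COS(C)(=O)=O
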